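The route rests on cutting the (E)-4-hydroxy-3-methylbut-2-enyl chain at ring carbon C3 of the benzoate into three pieces: the benzylic carbon C1′, prop-2-yn-1-ol (C2′–C4′) and a methyl group. The feature exploited is the trisubstituted C2′=C3′ alkene, whose C3′ methyl sits cis to C1′. Syn methylalumination of the alkyne, then stereoretentive palladium-catalysed benzylation of the resulting alkenylalane, makes the C3′–CH3 and C1′–C2′ bonds in one flask and fixes that geometry. The precursor is a benzylic chloride on the otherwise complete benzene ring: methyl ester at C1, TIPS ether at C4, and the (S)-4-silyloxy-3-methylbutyl chain at C5. The enone arm is grown afterwards.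

Key step: step 9

Remark: the carbinol centre made in step 13 is left uncontrolled because step 15 erases it. Early loss of the tertiary TMS ether after step 13 would be harmless, since that alcohol is inert in steps 14 and 15 and is free in the target.

Step 1
Reactants: 1 methyl (R)-3-hydroxy-2-methylpropanoate
Product: 2 methyl (R)-3-(tert-butyldimethylsilyloxy)-2-methylpropanoate
Conditions: TBSCl, imidazole, CH2Cl2, 0 °C → rt
Reagents that add atoms: tert-butyldimethylsilyl chloride, CC(C)(C)[Si](C)(C)Cl
Why: Silyl ether formation, in which imidazole-activated TBSCl caps the unhindered primary alcohol without touching the ester or the adjacent stereocentre.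

Step 2
Reactants: 2 methyl (R)-3-(tert-butyldimethylsilyloxy)-2-methylpropanoate
Product: 3 (R)-3-(tert-butyldimethylsilyloxy)-2-methylpropanal
Conditions: i-Bu2AlH (1.05 equiv), CH2Cl2, −78 °C
Reagents that add atoms: none
Why: Partial ester reduction, in which the tetrahedral aluminium hemiacetal persists at −78 °C until the quench so that reduction should stop at the aldehyde, which is used crude to keep the α-centre from enolising.

Step 3
Reactants: 3 (R)-3-(tert-butyldimethylsilyloxy)-2-methylpropanal
Product: 4 (S)-tert-butyl(dimethyl)[(2-methylbut-3-enyl)oxy]silane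
Conditions: Ph3PCH3Br, n-BuLi, THF, 0 °C; then 3, −78 °C → rt
Reagents that add atoms: methyltriphenylphosphonium bromide, C[P+](c1ccccc1)(c1ccccc1)c1ccccc1.[Br-]
Why: Wittig methylenation, in which the non-stabilised ylide adds to the aldehyde faster than it deprotonates it at low temperature, so the configuration is carried over (the descriptor changes from R to S only through the priority change).

Step 4
Reactants: 5 methyl 3-formyl-4-hydroxybenzoate
Product: 6 methyl 3-formyl-4-hydroxy-5-iodobenzoate
Conditions: NIS, TFA/MeCN, rt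
Reagents that add atoms: N-iodosuccinimide, O=C1CCC(=O)N1I
Why: Electrophilic aromatic iodination, directed by the hydroxyl group to its only free ortho position C5, which is also meta to both acceptor groups.

Step 5
Reactants: 4 (S)-tert-butyl(dimethyl)[(2-methylbut-3-enyl)oxy]silane; 6 methyl 3-formyl-4-hydroxy-5-iodobenzoate
Product: 8 methyl 5-[(3S)-4-(tert-butyldimethylsilyloxy)-3-methylbutyl]-3-formyl-4-hydroxybenzoate, via B-alkyl-9-BBN adduct 7 (not isolated)
Conditions: 4 (slight excess over borane), 9-BBN-H, THF, 0 °C → rt; then 6, PdCl2(dppf) (5 mol %), aq. K3PO4, DMF, 50 °C; peroxide-free work-up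
Reagents that add atoms: 9-borabicyclo[3.3.1]nonane (9-BBN-H), B1C2CCCC1CCC2 (its boron and ring stay only in 7)
Why: Anti-Markovnikov hydroboration followed by B-alkyl Suzuki–Miyaura coupling, run on the free phenol because an aryl silyl ether of so acidic a phenol would not outlast aqueous base; the doubly acceptor-substituted aryl iodide still adds readily to palladium and the remote stereocentre is untouched.

Step 6
Reactants: 8 methyl 5-[(3S)-4-(tert-butyldimethylsilyloxy)-3-methylbutyl]-3-formyl-4-hydroxybenzoate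
Product: 9 methyl 5-[(3S)-4-(tert-butyldimethylsilyloxy)-3-methylbutyl]-3-formyl-4-(triisopropylsilyloxy)benzoate
Conditions: TIPSOTf, 2,6-lutidine, CH2Cl2, 0 °C
Reagents that add atoms: triisopropylsilyl trifluoromethanesulfonate, CC(C)[Si](OS(=O)(=O)C(F)(F)F)(C(C)C)C(C)C
Why: Silyl ether formation with a silyl triflate, reactive enough for the flanked, hydrogen-bonded phenol and placed after the only aqueous-base step before the key step.

Step 7
Reactants: 9 methyl 5-[(3S)-4-(tert-butyldimethylsilyloxy)-3-methylbutyl]-3-formyl-4-(triisopropylsilyloxy)benzoate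
Product: 10 methyl 5-[(3S)-4-(tert-butyldimethylsilyloxy)-3-methylbutyl]-3-(hydroxymethyl)-4-(triisopropylsilyloxy)benzoate
Conditions: BH3·THF, THF, 0 °C; aqueous work-up
Reagents that add atoms: none
Why: Chemoselective borane reduction of the aldehyde, which passes through a neutral borate ester rather than a free alkoxide and so should avoid silyl migration from the phenol oxygen, while the aryl ester is reduced far more slowly.

Step 8
Reactants: 10 methyl 5-[(3S)-4-(tert-butyldimethylsilyloxy)-3-methylbutyl]-3-(hydroxymethyl)-4-(triisopropylsilyloxy)benzoate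
Product: 12 methyl 5-[(3S)-4-(tert-butyldimethylsilyloxy)-3-methylbutyl]-3-(chloromethyl)-4-(triisopropylsilyloxy)benzoate, via benzylic mesylate 11 (not isolated)
Conditions: MsCl, Et3N, LiCl, THF, 0 °C → rt
Reagents that add atoms: lithium chloride, [Li+].[Cl-]; methanesulfonyl chloride, CS(=O)(=O)Cl (its atoms stay only in 11)
Why: Mesylation followed by SN2 displacement with chloride under nearly neutral, HCl-free conditions, so both silyl ethers should survive.

Step 9
Reactants: 12 methyl 5-[(3S)-4-(tert-butyldimethylsilyloxy)-3-methylbutyl]-3-(chloromethyl)-4-(triisopropylsilyloxy)benzoate; 13 prop-2-yn-1-ol; 14 trimethylaluminium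
Product: 17 methyl 5-[(3S)-4-(tert-butyldimethylsilyloxy)-3-methylbutyl]-3-[(2E)-4-hydroxy-3-methylbut-2-enyl]-4-(triisopropylsilyloxy)benzoate, via dimethylaluminium prop-2-ynoxide 15 (not isolated), via (E)-alkenylalane 16 (not isolated)
Conditions: 13 (2 equiv), Me3Al (3 equiv per 13), Cp2ZrCl2 (25 mol % per 13), ClCH2CH2Cl, 0 °C → rt; volatiles and free Me3Al removed in vacuo; then 12, Pd(PPh3)4 (5 mol %), THF, rt
Reagents that add atoms: trimethylaluminium 14, C[Al](C)C (one methyl group stays in 17)
Why: Me3Al first turns 13 into the aluminium alkoxide 15 with loss of methane, and the methylzirconocene–alane pair formed from Cp2ZrCl2 and Me3Al then delivers methyl and metal to the same face of the triple bond, methyl to the internal carbon and metal to the unhindered terminal carbon, leaving the (E)-alkenylalane 16 after exchange of zirconium for aluminium. Zerovalent palladium inserts into the benzylic C–Cl bond of 12, the alkenyl group passes from aluminium to the divalent benzylpalladium chloride with retention, and reductive elimination forms the C1′–C2′ bond. The closest known reaction type is zirconium-catalysed methylalumination of a terminal alkyne followed by palladium- or nickel-catalysed Negishi-type coupling of the alkenylalane with a benzylic chloride. No ring is closed and no stereocentre is created; the selectivity needed is the regiochemistry and geometry of the alkene, secured by the terminal alkyne (a single unhindered CH terminus for the metal) and by the syn-addition/retention sequence, which puts the new methyl cis to the benzylic carbon. Chemoselectivity rests on four points: the benzylpalladium species has no β-hydrogen, the sp2 alkenyl group transfers faster than methyl once free Me3Al has been pumped off, THF tempers the Lewis acidity so that the chloride next to the bulky, weakly donating OTIPS group should not ionise, and the aryl ester and silyl ethers are inert to alanes at room temperature. The (S)-centre in the C5 chain is remote and unaffected, and the primary allylic alcohol is released on aqueous work-up.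

Step 10
Reactants: 17 methyl 5-[(3S)-4-(tert-butyldimethylsilyloxy)-3-methylbutyl]-3-[(2E)-4-hydroxy-3-methylbut-2-enyl]-4-(triisopropylsilyloxy)benzoate
Product: 18 methyl 5-[(3S)-4-(tert-butyldimethylsilyloxy)-3-methylbutyl]-3-[(2E)-4-(tert-butyldiphenylsilyloxy)-3-methylbut-2-enyl]-4-(triisopropylsilyloxy)benzoate
Conditions: TBDPSCl, imidazole, CH2Cl2, rt
Reagents that add atoms: tert-butyldiphenylsilyl chloride, CC(C)(C)[Si](Cl)(c1ccccc1)c1ccccc1
Why: Silyl ether formation on the only free hydroxyl group, with TBDPS chosen because it resists acid far better than primary TBS yet falls to fluoride at the end.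

Step 11
Reactants: 18 methyl 5-[(3S)-4-(tert-butyldimethylsilyloxy)-3-methylbutyl]-3-[(2E)-4-(tert-butyldiphenylsilyloxy)-3-methylbut-2-enyl]-4-(triisopropylsilyloxy)benzoate
Product: 19 methyl 3-[(2E)-4-(tert-butyldiphenylsilyloxy)-3-methylbut-2-enyl]-5-[(3S)-4-hydroxy-3-methylbutyl]-4-(triisopropylsilyloxy)benzoate
Conditions: CSA (10 mol %), MeOH/CH2Cl2, 0 °C
Reagents that add atoms: none
Why: Acid-catalysed methanolysis selective for the primary alkyl TBS ether, since TBDPS ethers and aryl TIPS ethers are much slower under acid and methanol cannot scramble a methyl ester.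

Step 12
Reactants: 19 methyl 3-[(2E)-4-(tert-butyldiphenylsilyloxy)-3-methylbut-2-enyl]-5-[(3S)-4-hydroxy-3-methylbutyl]-4-(triisopropylsilyloxy)benzoate
Product: 20 methyl 3-[(2E)-4-(tert-butyldiphenylsilyloxy)-3-methylbut-2-enyl]-5-[(3S)-3-methyl-4-oxobutyl]-4-(triisopropylsilyloxy)benzoate
Conditions: Dess–Martin periodinane, CH2Cl2, 0 °C → rt
Reagents that add atoms: none
Why: Dess–Martin oxidation, a fast and base-free conversion of the primary alcohol into the aldehyde, which is used without chromatography so that the α-methyl centre keeps its configuration.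

Step 13
Reactants: 20 methyl 3-[(2E)-4-(tert-butyldiphenylsilyloxy)-3-methylbut-2-enyl]-5-[(3S)-3-methyl-4-oxobutyl]-4-(triisopropylsilyloxy)benzoate; 21 3-methyl-3-(trimethylsilyloxy)but-1-yne
Product: 24 methyl 3-[(2E)-4-(tert-butyldiphenylsilyloxy)-3-methylbut-2-enyl]-5-[(3S,5E)-4-hydroxy-3,7-dimethyl-7-(trimethylsilyloxy)oct-5-enyl]-4-(triisopropylsilyloxy)benzoate (both C4 epimers), via (E)-alkenylzirconocene chloride 22 (not isolated), via (E)-alkenyl(methyl)zinc 23 (not isolated)
Conditions: 21, Cp2Zr(H)Cl, CH2Cl2, rt; Me2Zn, toluene, −65 °C; then 20, 0 °C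
Reagents that add atoms: Cp2Zr(H)Cl, [H][Zr](Cl)(C1C=CC=C1)C1C=CC=C1 (zirconium stays only in 22); dimethylzinc, C[Zn]C (zinc stays only in 23)
Why: Hydrozirconation, zirconium-to-zinc transmetalation and 1,2-addition to the aldehyde, in which syn addition of Zr–H with zirconium at the terminal carbon sets the (E)-alkene and the mild alkenylzinc attacks the aldehyde but neither the aryl ester nor the α-proton; the new carbinol centre needs no control.

Step 14
Reactants: 24 methyl 3-[(2E)-4-(tert-butyldiphenylsilyloxy)-3-methylbut-2-enyl]-5-[(3S,5E)-4-hydroxy-3,7-dimethyl-7-(trimethylsilyloxy)oct-5-enyl]-4-(triisopropylsilyloxy)benzoate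
Product: 25 3-[(2E)-4-(tert-butyldiphenylsilyloxy)-3-methylbut-2-enyl]-5-[(3S,5E)-4-hydroxy-3,7-dimethyl-7-(trimethylsilyloxy)oct-5-enyl]-4-(triisopropylsilyloxy)benzoic acid
Conditions: Me3SnOH, ClCH2CH2Cl, 80 °C; dilute aq. HCl wash
Reagents that add atoms: trimethyltin hydroxide, C[Sn](C)(C)O (supplies the new carboxyl oxygen)
Why: Me3SnOH-mediated ester cleavage through a tin carboxylate, scheduled before the ketone exists so that no epimerisable centre or Michael acceptor meets heat and a hydroxide source, and while the phenol is still silylated so that the unhindered benzoate keeps its electrophilicity.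

Step 15
Reactants: 25 3-[(2E)-4-(tert-butyldiphenylsilyloxy)-3-methylbut-2-enyl]-5-[(3S,5E)-4-hydroxy-3,7-dimethyl-7-(trimethylsilyloxy)oct-5-enyl]-4-(triisopropylsilyloxy)benzoic acid
Product: 26 3-[(2E)-4-(tert-butyldiphenylsilyloxy)-3-methylbut-2-enyl]-5-[(3S,5E)-3,7-dimethyl-4-oxo-7-(trimethylsilyloxy)oct-5-enyl]-4-(triisopropylsilyloxy)benzoic acid
Conditions: Dess–Martin periodinane, CH2Cl2, 0 °C → rt
Reagents that add atoms: none
Why: Dess–Martin oxidation of the only oxidisable hydroxyl group, which merges both carbinol epimers into one (E)-enone in a non-basic medium that tolerates the free acid and preserves the now α-carbonyl (S)-centre.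

Step 16
Reactants: 26 3-[(2E)-4-(tert-butyldiphenylsilyloxy)-3-methylbut-2-enyl]-5-[(3S,5E)-3,7-dimethyl-4-oxo-7-(trimethylsilyloxy)oct-5-enyl]-4-(triisopropylsilyloxy)benzoic acid
Product: 27 4-hydroxy-3-[(2E)-4-hydroxy-3-methylbut-2-enyl]-5-[(3S,5E)-7-hydroxy-3,7-dimethyl-4-oxooct-5-enyl]benzoic acid (CNP0120226.2)
Conditions: Bu4NF/AcOH (1:1, excess), THF, 0 °C → rt
Reagents that add atoms: none
Why: Fluoride-mediated global desilylation, in which acetic acid buffers the medium so that the aryl TIPS, primary TBDPS and tertiary TMS ethers should all cleave without enolising the ketone and without the strong acid that could cyclise the phenol onto the allylic alcohol.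

Compound list
1 | methyl (R)-3-hydroxy-2-methylpropanoate | COC(=O)[C@H](C)CO | starting material
2 | methyl (R)-3-(tert-butyldimethylsilyloxy)-2-methylpropanoate | COC(=O)[C@H](C)CO[Si](C)(C)C(C)(C)C | intermediate
3 | (R)-3-(tert-butyldimethylsilyloxy)-2-methylpropanal | O=C[C@H](C)CO[Si](C)(C)C(C)(C)C | intermediate
4 | (S)-tert-butyl(dimethyl)[(2-methylbut-3-enyl)oxy]silane | C=C[C@H](C)CO[Si](C)(C)C(C)(C)C | intermediate
5 | methyl 3-formyl-4-hydroxybenzoate | COC(=O)c1ccc(O)c(C=O)c1 | starting material
6 | methyl 3-formyl-4-hydroxy-5-iodobenzoate | COC(=O)c1cc(I)c(O)c(C=O)c1 | intermediate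
7 | 9-[(3S)-4-(tert-butyldimethylsilyloxy)-3-methylbutyl]-9-borabicyclo[3.3.1]nonane | B1(CC[C@H](C)CO[Si](C)(C)C(C)(C)C)C2CCCC1CCC2 | intermediate (not isolated)
8 | methyl 5-[(3S)-4-(tert-butyldimethylsilyloxy)-3-methylbutyl]-3-formyl-4-hydroxybenzoate | COC(=O)c1cc(C=O)c(O)c(CC[C@H](C)CO[Si](C)(C)C(C)(C)C)c1 | intermediate
9 | methyl 5-[(3S)-4-(tert-butyldimethylsilyloxy)-3-methylbutyl]-3-formyl-4-(triisopropylsilyloxy)benzoate | COC(=O)c1cc(C=O)c(O[Si](C(C)C)(C(C)C)C(C)C)c(CC[C@H](C)CO[Si](C)(C)C(C)(C)C)c1 | intermediate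
10 | methyl 5-[(3S)-4-(tert-butyldimethylsilyloxy)-3-methylbutyl]-3-(hydroxymethyl)-4-(triisopropylsilyloxy)benzoate | COC(=O)c1cc(CO)c(O[Si](C(C)C)(C(C)C)C(C)C)c(CC[C@H](C)CO[Si](C)(C)C(C)(C)C)c1 | intermediate
11 | methyl 5-[(3S)-4-(tert-butyldimethylsilyloxy)-3-methylbutyl]-3-[(methylsulfonyloxy)methyl]-4-(triisopropylsilyloxy)benzoate | COC(=O)c1cc(COS(C)(=O)=O)c(O[Si](C(C)C)(C(C)C)C(C)C)c(CC[C@H](C)CO[Si](C)(C)C(C)(C)C)c1 | intermediate (not isolated)
12 | methyl 5-[(3S)-4-(tert-butyldimethylsilyloxy)-3-methylbutyl]-3-(chloromethyl)-4-(triisopropylsilyloxy)benzoate | COC(=O)c1cc(CCl)c(O[Si](C(C)C)(C(C)C)C(C)C)c(CC[C@H](C)CO[Si](C)(C)C(C)(C)C)c1 | intermediate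
13 | prop-2-yn-1-ol | C#CCO | starting material
14 | trimethylaluminium | C[Al](C)C | starting material
15 | dimethyl(prop-2-ynyloxy)aluminium | C#CCO[Al](C)C | intermediate (not isolated)
16 | [(1E)-3-(dimethylaluminiooxy)-2-methylprop-1-enyl]dimethylaluminium | C/C(=C\[Al](C)C)CO[Al](C)C | intermediate (not isolated)
17 | methyl 5-[(3S)-4-(tert-butyldimethylsilyloxy)-3-methylbutyl]-3-[(2E)-4-hydroxy-3-methylbut-2-enyl]-4-(triisopropylsilyloxy)benzoate | C/C(=C\Cc1cc(C(=O)OC)cc(CC[C@H](C)CO[Si](C)(C)C(C)(C)C)c1O[Si](C(C)C)(C(C)C)C(C)C)CO | intermediate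
18 | methyl 5-[(3S)-4-(tert-butyldimethylsilyloxy)-3-methylbutyl]-3-[(2E)-4-(tert-butyldiphenylsilyloxy)-3-methylbut-2-enyl]-4-(triisopropylsilyloxy)benzoate | C/C(=C\Cc1cc(C(=O)OC)cc(CC[C@H](C)CO[Si](C)(C)C(C)(C)C)c1O[Si](C(C)C)(C(C)C)C(C)C)CO[Si](c1ccccc1)(c1ccccc1)C(C)(C)C | intermediate
19 | methyl 3-[(2E)-4-(tert-butyldiphenylsilyloxy)-3-methylbut-2-enyl]-5-[(3S)-4-hydroxy-3-methylbutyl]-4-(triisopropylsilyloxy)benzoate | C/C(=C\Cc1cc(C(=O)OC)cc(CC[C@H](C)CO)c1O[Si](C(C)C)(C(C)C)C(C)C)CO[Si](c1ccccc1)(c1ccccc1)C(C)(C)C | intermediate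
20 | methyl 3-[(2E)-4-(tert-butyldiphenylsilyloxy)-3-methylbut-2-enyl]-5-[(3S)-3-methyl-4-oxobutyl]-4-(triisopropylsilyloxy)benzoate | C/C(=C\Cc1cc(C(=O)OC)cc(CC[C@H](C)C=O)c1O[Si](C(C)C)(C(C)C)C(C)C)CO[Si](c1ccccc1)(c1ccccc1)C(C)(C)C | intermediate
21 | 3-methyl-3-(trimethylsilyloxy)but-1-yne | C#CC(C)(C)O[Si](C)(C)C | starting material
22 | chlorobis(cyclopentadienyl)[(1E)-3-methyl-3-(trimethylsilyloxy)but-1-enyl]zirconium | C[Si](C)(C)OC(C)(C)/C=C/[Zr](Cl)(C1C=CC=C1)C1C=CC=C1 | intermediate (not isolated)
23 | methyl[(1E)-3-methyl-3-(trimethylsilyloxy)but-1-enyl]zinc | C[Zn]/C=C/C(C)(C)O[Si](C)(C)C | intermediate (not isolated)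
24 | methyl 3-[(2E)-4-(tert-butyldiphenylsilyloxy)-3-methylbut-2-enyl]-5-[(3S,5E)-4-hydroxy-3,7-dimethyl-7-(trimethylsilyloxy)oct-5-enyl]-4-(triisopropylsilyloxy)benzoate, both C4 epimers | C/C(=C\Cc1cc(C(=O)OC)cc(CC[C@H](C)C(O)/C=C/C(C)(C)O[Si](C)(C)C)c1O[Si](C(C)C)(C(C)C)C(C)C)CO[Si](c1ccccc1)(c1ccccc1)C(C)(C)C | intermediate
25 | 3-[(2E)-4-(tert-butyldiphenylsilyloxy)-3-methylbut-2-enyl]-5-[(3S,5E)-4-hydroxy-3,7-dimethyl-7-(trimethylsilyloxy)oct-5-enyl]-4-(triisopropylsilyloxy)benzoic acid, both C4 epimers | C/C(=C\Cc1cc(C(=O)O)cc(CC[C@H](C)C(O)/C=C/C(C)(C)O[Si](C)(C)C)c1O[Si](C(C)C)(C(C)C)C(C)C)CO[Si](c1ccccc1)(c1ccccc1)C(C)(C)C | intermediate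
26 | 3-[(2E)-4-(tert-butyldiphenylsilyloxy)-3-methylbut-2-enyl]-5-[(3S,5E)-3,7-dimethyl-4-oxo-7-(trimethylsilyloxy)oct-5-enyl]-4-(triisopropylsilyloxy)benzoic acid | C/C(=C\Cc1cc(C(=O)O)cc(CC[C@H](C)C(=O)/C=C/C(C)(C)O[Si](C)(C)C)c1O[Si](C(C)C)(C(C)C)C(C)C)CO[Si](c1ccccc1)(c1ccccc1)C(C)(C)C | intermediate
27 | 4-hydroxy-3-[(2E)-4-hydroxy-3-methylbut-2-enyl]-5-[(3S,5E)-7-hydroxy-3,7-dimethyl-4-oxooct-5-enyl]benzoic acid | C/C(=C\Cc1cc(C(=O)O)cc(CC[C@H](C)C(=O)/C=C/C(C)(C)O)c1O)CO | target

Total step count: 16.
Longest linear sequence: 15 steps (from 1 through steps 1–3 and 5–16 to 27).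

Steps most likely to fail

Step 9 (key step).
- What may go wrong: methyl may transfer to the benzylpalladium intermediate instead of the alkenyl group if free Me3Al is not fully removed. The alkoxide-bearing alane may transmetalate sluggishly. The benzylic chloride may ionise under Lewis acid. Any loss of regiochemical purity in the carbometalation can no longer be corrected after the coupling.
- Fallback (reversed polarity, same two bonds): it sets out from alane 16 and chloride 12 and comes back to the route at 18. Alane 16 is quenched with I2 in THF at −30 °C to (E)-3-iodo-2-methylprop-2-en-1-ol F1. This can be freed of any regioisomer and is then silylated (TBDPSCl, imidazole, CH2Cl2) to tert-butyl{[(2E)-3-iodo-2-methylprop-2-enyl]oxy}diphenylsilane F2. Chloride 12 is converted with Zn dust and LiCl in THF into the benzylic zinc chloride F3. Negishi coupling of F3 with F2 (Pd(PPh3)4, THF, rt) should give 18 with retention of the alkene geometry, so step 10 is absorbed.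

Step 5.
- What may go wrong: the ortho-phenoxide may bind palladium and slow oxidative addition or transmetalation. Protodeiodination may compete. The salicylaldehyde unit may hold back boron as a chelate. Any residual B–H would reduce the aldehyde.
- Fallback (base-free Negishi coupling on the already silylated arene): it sets out from 6 and from borane 7 and comes back at 9. Phenol 6 is silylated (TIPSOTf, 2,6-lutidine, CH2Cl2) to methyl 3-formyl-5-iodo-4-(triisopropylsilyloxy)benzoate F4. Borane 7 is cleaved with I2 and NaOMe in MeOH to tert-butyl{[(2S)-4-iodo-2-methylbutyl]oxy}dimethylsilane F5. Zinc insertion into F5 (Zn dust, LiCl, THF) gives the alkylzinc iodide F6. PdCl2(dppf)-catalysed coupling of F6 with F4 in anhydrous THF, where neither the aryl silyl ether nor the aldehyde is attacked, should give 9 directly and absorb step 6.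

Step 14.
- What may go wrong: the aryl silyl ether may be lost early under the hot hydroxide source. The phenolate-type donor then deactivates the para ester, so hydrolysis may stall at a tolerable temperature.
- Fallback (redox detour instead of acyl substitution): it sets out from 24 and comes back at 26. The ester of 24 is reduced with i-Bu2AlH (CH2Cl2, −78 → 0 °C) to the benzylic/allylic diol F7. Both carbinols are oxidised together with Dess–Martin periodinane to the keto aldehyde F8. Pinnick oxidation (NaClO2, NaH2PO4, 2-methylbut-2-ene, t-BuOH/H2O) takes only the aryl aldehyde to the acid 26 under weakly acidic conditions that spare the enone and its α-centre.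

Further compounds
F1 | step 9 | (E)-3-iodo-2-methylprop-2-en-1-ol | C/C(=C\I)CO
F2 | step 9 | tert-butyl{[(2E)-3-iodo-2-methylprop-2-enyl]oxy}diphenylsilane | C/C(=C\I)CO[Si](c1ccccc1)(c1ccccc1)C(C)(C)C
F3 | step 9 | {3-[(3S)-4-(tert-butyldimethylsilyloxy)-3-methylbutyl]-5-(methoxycarbonyl)-2-(triisopropylsilyloxy)benzyl}zinc chloride | COC(=O)c1cc(C[Zn]Cl)c(O[Si](C(C)C)(C(C)C)C(C)C)c(CC[C@H](C)CO[Si](C)(C)C(C)(C)C)c1
F4 | step 5 | methyl 3-formyl-5-iodo-4-(triisopropylsilyloxy)benzoate | COC(=O)c1cc(I)c(O[Si](C(C)C)(C(C)C)C(C)C)c(C=O)c1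
F5 | step 5 | tert-butyl{[(2S)-4-iodo-2-methylbutyl]oxy}dimethylsilane | ICC[C@H](C)CO[Si](C)(C)C(C)(C)C
F6 | step 5 | [(3S)-4-(tert-butyldimethylsilyloxy)-3-methylbutyl]zinc iodide | I[Zn]CC[C@H](C)CO[Si](C)(C)C(C)(C)C
F7 | step 14 | {3-[(2E)-4-(tert-butyldiphenylsilyloxy)-3-methylbut-2-enyl]-5-[(3S,5E)-4-hydroxy-3,7-dimethyl-7-(trimethylsilyloxy)oct-5-enyl]-4-(triisopropylsilyloxy)phenyl}methanol | C/C(=C\Cc1cc(CO)cc(CC[C@H](C)C(O)/C=C/C(C)(C)O[Si](C)(C)C)c1O[Si](C(C)C)(C(C)C)C(C)C)CO[Si](c1ccccc1)(c1ccccc1)C(C)(C)C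
F8 | step 14 | 3-[(2E)-4-(tert-butyldiphenylsilyloxy)-3-methylbut-2-enyl]-5-[(3S,5E)-3,7-dimethyl-4-oxo-7-(trimethylsilyloxy)oct-5-enyl]-4-(triisopropylsilyloxy)benzaldehyde | C/C(=C\Cc1cc(C=O)cc(CC[C@H](C)C(=O)/C=C/C(C)(C)O[Si](C)(C)C)c1O[Si](C(C)C)(C(C)C)C(C)C)CO[Si](c1ccccc1)(c1ccccc1)C(C)(C)C
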